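**Strategy**

Everything rests on cutting the heptane chain at C2–C3 and on letting the C5 carbinol dictate C3. Cross-metathesis joins a racemic ring A aryl vinyl carbinol to an enantiopure ring B homoallylic alcohol, giving an (E)-hept-2-ene-1,5-diol with benzyl-protected phenols. Because C1 is benzylic to the electron-rich ring A and C3 sits 1,3 to the C5 hydroxyl, catalytic Re2O7 can move the C1 oxygen to C3 while benzaldehyde dimethyl acetal locks the 3,5-diol as its all-equatorial benzylidene acetal. One operation thus makes the C3–O bond, closes the 1,3-dioxane and sets the syn relationship for either C1 epimer.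

Key step: step 7

Assumption: chain atoms are numbered C1 (on ring A, the 3,4-dihydroxy-5-methoxyphenyl ring) to C7 (on ring B, the 4-hydroxyphenyl ring); Ipc = isopinocampheyl, and (+)-Ipc2BOMe is the methoxyborane derived from (−)-α-pinene; the ring B acid is bought as its methyl ester.

**Route**

Step 1
Reactants: 1 3,4-dihydroxy-5-methoxybenzaldehyde; 2 benzyl bromide
Product: 3 3,4-bis(benzyloxy)-5-methoxybenzaldehyde
Conditions: BnBr (2.4 equiv), K2CO3 (3 equiv), DMF, 60 °C
Reagents that add atoms: benzyl bromide, BrCc1ccccc1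
Why: Williamson etherification, in which carbonate deprotonates both phenols and the phenoxides displace bromide by SN2 while the aldehyde is inert.

Step 2
Reactants: 3 3,4-bis(benzyloxy)-5-methoxybenzaldehyde; 4 vinylmagnesium bromide
Product: 5 (RS)-1-[3,4-bis(benzyloxy)-5-methoxyphenyl]prop-2-en-1-ol
Conditions: CH2=CHMgBr (1.2 equiv), THF, −78 → 0 °C; then sat. aq. NH4Cl
Reagents that add atoms: vinylmagnesium bromide, C=C[Mg]Br
Why: Grignard 1,2-addition to a non-enolisable aromatic aldehyde gives the secondary allylic carbinol, made as the racemate on purpose because the C1 configuration is erased in step 7.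

Step 3
Reactants: 6 methyl 3-(4-hydroxyphenyl)propanoate; 2 benzyl bromide
Product: 7 methyl 3-[4-(benzyloxy)phenyl]propanoate
Conditions: BnBr (1.2 equiv), K2CO3 (2 equiv), acetone, reflux
Reagents that add atoms: benzyl bromide, BrCc1ccccc1
Why: Williamson etherification of the single phenol; the methyl ester is untouched by carbonate in acetone.

Step 4
Reactants: 7 methyl 3-[4-(benzyloxy)phenyl]propanoate
Product: 9 3-[4-(benzyloxy)phenyl]propanal, via aluminium hemiacetal 8 (not isolated)
Conditions: i-Bu2AlH (1.05 equiv), CH2Cl2, −78 °C; then aq. potassium sodium tartrate, rt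
Reagents that add atoms: none
Why: Partial ester reduction with i-Bu2AlH, in which one hydride adds at −78 °C and the tetrahedral aluminium hemiacetal 8 persists until hydrolytic work-up, so the aldehyde appears only after the hydride is destroyed.

Step 5
Reactants: 9 3-[4-(benzyloxy)phenyl]propanal; 10 allylmagnesium bromide
Product: 12 (3S)-1-[4-(benzyloxy)phenyl]hex-5-en-3-ol, via borinate ester 11 (not isolated)
Conditions: (+)-Ipc2BOMe (1.3 equiv), allylMgBr (1.2 equiv), Et2O, 0 °C → rt; then 9, −78 °C; then 3 M NaOH, 30% H2O2, 0 °C → rt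
Reagents that add atoms: allylmagnesium bromide, C=CC[Mg]Br
Why: Brown asymmetric allylboration, in which the B-allyl borane formed in the flask transfers allyl through a closed six-membered chair transition state to the Re face of the aldehyde, so the (−)-α-pinene-derived isopinocampheyl groups set C5 as S under reagent control before oxidative work-up cleaves borinate 11.

Step 6
Reactants: 5 (RS)-1-[3,4-bis(benzyloxy)-5-methoxyphenyl]prop-2-en-1-ol (2.5 equiv); 12 (3S)-1-[4-(benzyloxy)phenyl]hex-5-en-3-ol
Product: 13 (2E,5S)-1-[3,4-bis(benzyloxy)-5-methoxyphenyl]-7-[4-(benzyloxy)phenyl]hept-2-ene-1,5-diol (both C1 epimers)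
Conditions: second-generation Hoveyda–Grubbs catalyst (5 mol %), 1,4-benzoquinone (10 mol %), CH2Cl2, 40 °C
Reagents that add atoms: none
Why: Olefin cross-metathesis between a fast-reacting terminal homoallylic alcohol and a slower secondary allylic alcohol used in excess favours the cross product and, being reversible, the E alkene; benzoquinone suppresses ruthenium-hydride isomerisation of 5, and free hydroxyls and benzyl ethers are tolerated.

Step 7
Reactants: 13 (2E,5S)-1-[3,4-bis(benzyloxy)-5-methoxyphenyl]-7-[4-(benzyloxy)phenyl]hept-2-ene-1,5-diol (both C1 epimers); 14 benzaldehyde dimethyl acetal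
Product: 16 (2S,4S,6S)-4-{(E)-2-[3,4-bis(benzyloxy)-5-methoxyphenyl]ethenyl}-6-{2-[4-(benzyloxy)phenyl]ethyl}-2-phenyl-1,3-dioxane, via transposed diol 15 (not isolated)
Conditions: Re2O7 (5 mol %), PhCH(OMe)2 (3 equiv), CH2Cl2, 0 °C → rt; Et3N quench
Reagents that add atoms: benzaldehyde dimethyl acetal, COC(OC)c1ccccc1
Why: Re2O7 esterifies the C1 hydroxyl and the resulting allyl perrhenate rearranges reversibly through a six-membered chair-like [3,3] transition state that has ion-pair character because ring A stabilises positive charge at C1, so the oxygen arrives at C3 and the alkene ends up conjugated with ring A (diol 15). The closest known reaction type is the Re2O7-catalysed 1,3-transposition of δ-hydroxy allylic alcohols run with an acetal donor to give 1,3-syn-diol acetals. The dioxane closes when the acid present exchanges a methoxy group of 14 for one of the two hydroxyls and the other hydroxyl adds to the derived oxocarbenium ion in a 6-endo-trig mode; only the C3-oxygenated isomer can form this six-membered acetal, which therefore drains the C1/C3 equilibrium. C3 is set under thermodynamic control by the fixed C5 centre: the cinnamyl-type C3–O bond keeps re-ionising under the catalyst, the C3 epimers equilibrate, and the chair acetal with the styrenyl and arylethyl groups both equatorial, which is the syn-diol, is the sink for both C1 epimers of 13. The acetal carbon is set in the same way by reversible acetal exchange, its phenyl group settling equatorial. The step needs regioselectivity (oxygen at C3, not C1) and 1,3-syn diastereoselectivity, secured by conjugation of the new alkene with ring A, by the 1,3-spacing of C3 and C5 that allows a six-membered acetal, and by the all-equatorial chair.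

Step 8
Reactants: 16 (2S,4S,6S)-4-{(E)-2-[3,4-bis(benzyloxy)-5-methoxyphenyl]ethenyl}-6-{2-[4-(benzyloxy)phenyl]ethyl}-2-phenyl-1,3-dioxane
Product: 17 (2S,4R,6S)-4-{2-[3,4-bis(benzyloxy)-5-methoxyphenyl]ethyl}-6-{2-[4-(benzyloxy)phenyl]ethyl}-2-phenyl-1,3-dioxane
Conditions: TsNHNH2 (10 equiv, in portions), NaOAc (12 equiv), DME/H2O, reflux
Reagents that add atoms: none
Why: Diimide reduction, in which HN=NH released from the sulfonyl hydrazide transfers two hydrogens suprafacially through a six-membered cyclic transition state to the non-polar C1=C2 bond only, so the allylic C3–O bond, the acetal, the benzyl ethers and all three stereocentres are untouched.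

Step 9
Reactants: 17 (2S,4R,6S)-4-{2-[3,4-bis(benzyloxy)-5-methoxyphenyl]ethyl}-6-{2-[4-(benzyloxy)phenyl]ethyl}-2-phenyl-1,3-dioxane
Product: 18 (3R,5S)-1-(3,4-dihydroxy-5-methoxyphenyl)-7-(4-hydroxyphenyl)heptane-3,5-diol
Conditions: H2 (1 atm), Pd(OH)2/C (20 wt %), MeOH/EtOAc, rt
Reagents that add atoms: none
Why: Catalytic hydrogenolysis cleaves the benzylic C–O bonds of the three aryl benzyl ethers and of the benzylidene acetal, while the now unactivated secondary C–O bonds at C3 and C5 are left alone, so the syn-diol is released with its configuration intact.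

**Compound list**

1 | 3,4-dihydroxy-5-methoxybenzaldehyde | COc1cc(C=O)cc(O)c1O | starting material
2 | benzyl bromide | BrCc1ccccc1 | starting material
3 | 3,4-bis(benzyloxy)-5-methoxybenzaldehyde | COc1cc(C=O)cc(OCc2ccccc2)c1OCc1ccccc1 | intermediate
4 | vinylmagnesium bromide | C=C[Mg]Br | starting material
5 | (RS)-1-[3,4-bis(benzyloxy)-5-methoxyphenyl]prop-2-en-1-ol (racemate) | COc1cc(C(O)C=C)cc(OCc2ccccc2)c1OCc1ccccc1 | intermediate
6 | methyl 3-(4-hydroxyphenyl)propanoate | COC(=O)CCc1ccc(O)cc1 | starting material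
7 | methyl 3-[4-(benzyloxy)phenyl]propanoate | COC(=O)CCc1ccc(OCc2ccccc2)cc1 | intermediate
8 | {3-[4-(benzyloxy)phenyl]-1-methoxypropoxy}bis(2-methylpropyl)aluminium (not isolated) | COC(CCc1ccc(OCc2ccccc2)cc1)O[Al](CC(C)C)CC(C)C | intermediate
9 | 3-[4-(benzyloxy)phenyl]propanal | O=CCCc1ccc(OCc2ccccc2)cc1 | intermediate
10 | allylmagnesium bromide | C=CC[Mg]Br | starting material
11 | (3S)-1-[4-(benzyloxy)phenyl]hex-5-en-3-yl diisopinocampheylborinate (not isolated) | C=CC[C@H](CCc1ccc(OCc2ccccc2)cc1)OB([C@H]1C[C@H]2C[C@@H]([C@@H]1C)C2(C)C)[C@H]1C[C@H]2C[C@@H]([C@@H]1C)C2(C)C | intermediate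
12 | (3S)-1-[4-(benzyloxy)phenyl]hex-5-en-3-ol | C=CC[C@@H](O)CCc1ccc(OCc2ccccc2)cc1 | intermediate
13 | (2E,5S)-1-[3,4-bis(benzyloxy)-5-methoxyphenyl]-7-[4-(benzyloxy)phenyl]hept-2-ene-1,5-diol (both C1 epimers) | COc1cc(C(O)/C=C/C[C@@H](O)CCc2ccc(OCc3ccccc3)cc2)cc(OCc2ccccc2)c1OCc1ccccc1 | intermediate
14 | benzaldehyde dimethyl acetal | COC(OC)c1ccccc1 | starting material
15 | (1E,5S)-1-[3,4-bis(benzyloxy)-5-methoxyphenyl]-7-[4-(benzyloxy)phenyl]hept-1-ene-3,5-diol (C3 epimers in equilibrium; not isolated) | COc1cc(/C=C/C(O)C[C@@H](O)CCc2ccc(OCc3ccccc3)cc2)cc(OCc2ccccc2)c1OCc1ccccc1 | intermediate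
16 | (2S,4S,6S)-4-{(E)-2-[3,4-bis(benzyloxy)-5-methoxyphenyl]ethenyl}-6-{2-[4-(benzyloxy)phenyl]ethyl}-2-phenyl-1,3-dioxane (all-cis) | COc1cc(/C=C/[C@@H]2C[C@H](CCc3ccc(OCc4ccccc4)cc3)O[C@H](c3ccccc3)O2)cc(OCc2ccccc2)c1OCc1ccccc1 | intermediate
17 | (2S,4R,6S)-4-{2-[3,4-bis(benzyloxy)-5-methoxyphenyl]ethyl}-6-{2-[4-(benzyloxy)phenyl]ethyl}-2-phenyl-1,3-dioxane (all-cis) | COc1cc(CC[C@@H]2C[C@H](CCc3ccc(OCc4ccccc4)cc3)O[C@H](c3ccccc3)O2)cc(OCc2ccccc2)c1OCc1ccccc1 | intermediate
18 | (3R,5S)-1-(3,4-dihydroxy-5-methoxyphenyl)-7-(4-hydroxyphenyl)heptane-3,5-diol | COc1cc(CC[C@@H](O)C[C@@H](O)CCc2ccc(O)cc2)cc(O)c1O | target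

**Step count and risk**

Total step count: 9. Longest linear sequence: 7 steps (steps 3, 4, 5, 6, 7, 8 and 9; the ring A branch, steps 1 and 2, joins at step 6).

Steps most likely to fail:

Step 7 (key step). Ionisation of the electron-rich 1-aryl allyl system may outrun acetal capture, so that material is lost to oligomerisation, to capture by methanol, or to ring closure of the C5 hydroxyl onto C1 after alkene isomerisation. Equilibration at C3 may also stop short and leave the anti acetal. The fallback reaches the syn acetal by conjugate addition instead of transposition and sets out from 13: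
- MnO2 in CH2Cl2 at rt should oxidise only the benzylic allylic C1 hydroxyl, giving (2E,5S)-1-[3,4-bis(benzyloxy)-5-methoxyphenyl]-7-[4-(benzyloxy)phenyl]-5-hydroxyhept-2-en-1-one F1.
- Benzaldehyde with catalytic KOt-Bu in THF at 0 °C should add the hemiacetal alkoxide of the C5 hydroxyl to C3 (oxa-Michael addition under thermodynamic control), giving the all-cis acetal 1-[3,4-bis(benzyloxy)-5-methoxyphenyl]-2-[(2S,4S,6S)-6-{2-[4-(benzyloxy)phenyl]ethyl}-2-phenyl-1,3-dioxan-4-yl]ethan-1-one F2.
- NaBH4 in MeOH/THF should give the benzylic alcohol 1-[3,4-bis(benzyloxy)-5-methoxyphenyl]-2-[(2S,4R,6S)-6-{2-[4-(benzyloxy)phenyl]ethyl}-2-phenyl-1,3-dioxan-4-yl]ethan-1-ol F3 as C1 epimers.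
- H2 over Pd(OH)2/C in EtOAc/AcOH should remove the electron-rich benzylic hydroxyl together with the acetal and the three benzyl ethers, coming back to the route at the target 18.

Step 6. Ruthenium hydride from catalyst decay may isomerise the aryl vinyl carbinol to its saturated ketone, self-metathesis of either partner may compete, and turnover on the secondary allylic alcohol may be slow. The fallback replaces the carbinol by its enone, which cannot isomerise and does not homodimerise, and sets out from 5:
- MnO2 in CH2Cl2 should give 1-[3,4-bis(benzyloxy)-5-methoxyphenyl]prop-2-en-1-one F4, used fresh.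
- Cross-metathesis of F4 with 12 (second-generation Hoveyda–Grubbs catalyst, CH2Cl2, 40 °C) should give the E-enone (2E,5S)-1-[3,4-bis(benzyloxy)-5-methoxyphenyl]-7-[4-(benzyloxy)phenyl]-5-hydroxyhept-2-en-1-one F1.
- Luche 1,2-reduction (NaBH4, CeCl3·7H2O, MeOH, −40 °C) should return the C1 epimer mixture, coming back to the route at 13.

Step 8. Diimide may disproportionate faster than it reduces the 1,2-disubstituted styrene, leaving unsaturated material, or the hot buffered medium may ionise the cinnamyl-type acetal. The fallback gives up the stoichiometric pericyclic hydrogen transfer for homogeneous catalytic hydrogenation. Setting out from 16, H2 (1 atm) with RhCl(PPh3)3 (5 mol %) in benzene/EtOH at rt should saturate the alkene through the oxidative addition, insertion and reductive elimination cycle of monovalent rhodium. This cycle offers no path for hydrogenolysis of benzyl ethers, acetals or allylic C–O bonds. It comes back to the route at 17 and makes no new compound.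

Further compounds
F1 | step 7 | (2E,5S)-1-[3,4-bis(benzyloxy)-5-methoxyphenyl]-7-[4-(benzyloxy)phenyl]-5-hydroxyhept-2-en-1-one | COc1cc(C(=O)/C=C/C[C@@H](O)CCc2ccc(OCc3ccccc3)cc2)cc(OCc2ccccc2)c1OCc1ccccc1
F2 | step 7 | 1-[3,4-bis(benzyloxy)-5-methoxyphenyl]-2-[(2S,4S,6S)-6-{2-[4-(benzyloxy)phenyl]ethyl}-2-phenyl-1,3-dioxan-4-yl]ethan-1-one | COc1cc(C(=O)C[C@@H]2C[C@H](CCc3ccc(OCc4ccccc4)cc3)O[C@H](c3ccccc3)O2)cc(OCc2ccccc2)c1OCc1ccccc1
F3 | step 7 | 1-[3,4-bis(benzyloxy)-5-methoxyphenyl]-2-[(2S,4R,6S)-6-{2-[4-(benzyloxy)phenyl]ethyl}-2-phenyl-1,3-dioxan-4-yl]ethan-1-ol (C1 epimers) | COc1cc(C(O)C[C@@H]2C[C@H](CCc3ccc(OCc4ccccc4)cc3)O[C@H](c3ccccc3)O2)cc(OCc2ccccc2)c1OCc1ccccc1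
F4 | step 6 | 1-[3,4-bis(benzyloxy)-5-methoxyphenyl]prop-2-en-1-one | COc1cc(C(=O)C=C)cc(OCc2ccccc2)c1OCc1ccccc1
F0 | step 8 | none | none
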